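Set your flask beside amber: the same 3.0 mM of Cat and the same Sbt, but amber got 15 mM of Rea against your 10.0 mM, and its Sbt reads 44% at 10.0 d. Teal and green carry your Rea and read 58% and 58% at that time, though their Cat differs by a factor of 4.00 and yours lies between.

| setting | teal | green | amber | flask |
|---|---|---|---|---|
| Sbt | 20 mM | 20 mM | 20 mM | 20 mM |
| Rea | 10 mM | 10 mM | 15 mM | 10.0 mM |
| Cat | 1.5 mM | 6 mM | 3 mM | 3.0 mM |
| remark | run made earlier | run made earlier | run made earlier |  |
| time |  |  |  | 15 d |

| run | time / d | Sbt / % | Pdt / % |
|---|---|---|---|
| teal | 0.500 | 67 | 11 |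
| teal | 1.25 | 65 | 11 |
| teal | 2.50 | 61 | 8 |
| teal | 4.00 | 59 | 8 |
| teal | 5.00 | 62 | 7 |
| teal | 8.00 | 60 | 6 |
| teal | 10.0 | 58 | 8 |
| green | 1.25 | 63 | 8 |
| green | 2.50 | 61 | 9 |
| green | 4.00 | 61 | 6 |
| green | 5.00 | 60 | 8 |
| green | 6.00 | 61 | 5 |
| green | 8.00 | 60 | 6 |
| green | 10.0 | 58 | 7 |
| amber | 1.67 | 50 | 11 |
| amber | 4.00 | 44 | 11 |
| amber | 5.00 | 45 | 8 |
| amber | 8.00 | 46 | 7 |
| amber | 10.0 | 44 | 11 |

(readings scatter by 1.5 percentage points)

* at 15 d, what has stopped the reaction, if anything has (it is still moving / Rea has run out first / all of Sbt has reacted / forward and back rates have come level / no working catalyst is left)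
* share of the Sbt used up at 15 d
* Pdt at 15 d, in percent of the Sbt charged
* Sid at 15 d, in percent of the Sbt charged

- the analysis behind the earlier runs scatters by 1.5 percentage points, standard deviation
- the reaction counts as stopped when no species that holds the Sbt changes by six tenths of a point or more over the second half of the time

So teal and green, with the same Rea and different Cat, stand level within the scatter at that time, and amber, with more Rea and a Cat between theirs, stands lower in Sbt. Now compare rates at one moment. Take the forward rate as going with Sbt left times Rea left and the back rate with what was used, counting one Rea per Sbt, everything as a fraction of the Sbt charge. Their comparison drifts as used share grows and Rea falls: in teal at 0.500 d the quotient is 2.90, and over teal's last readings, with 40.2% used, it reads 6.91. Amber's last readings give 55.2% used and 6.25. Used share over Sbt left times Rea left, at rest, is the stopping quotient, an apparent equilibrium constant in units of the 20 mM Sbt charge. I take amber's reading, since more Rea stays in amber than in teal, so a point of scatter weighs less on amber's quotient.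

Solved for your charges, it gives me 39.5% used. The forecast, holding that “Cat sets speed, not endpoint”, says forward and back rates have come level, with 41% used, 7% Pdt and 34% Sid, its conversion a little above mine.

The flask gives 39.5% used, 6.48% Pdt and 33.0% Sid; its verdict: forward and back rates have come level. Working Cat in the flask is down to 2.23% of its charge at 15.0 d, with 97.8% as Zet, yet that loss moves the conversion by nothing. The flask's shares put back into the quotient give 6.22.

    Pdt + Cat ⇌ Sid + Cat, rate k1*[Cat]*[Pdt] forward; the back reaction follows from the equilibrium constant (k = 6.51 L mol⁻¹ h⁻¹)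
    Sbt + Rea ⇌ Pdt (K = 51.0 L mol⁻¹, k = 9.85 L mol⁻¹ h⁻¹)
    Sbt + Rea ⇌ Sid (K = 260 L mol⁻¹, k = 4.65 L mol⁻¹ h⁻¹)
    2 Cat → Zet (k = 20.3 L mol⁻¹ h⁻¹)

Cut Rea in your flask to 4.0 mM, all else held, and the quotient 6.25 gives 16.8% used. That neighbour computes to 16.8%, with 16.2% of its Rea still there.

All runs come from a simulation for substances that don't exist, and the scatter is random.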